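Ring B with C4, C18 and C19 (labdane numbering) comes from (R)-carvone, whose isopropenyl carbon becomes C4. Ring A is closed by inserting one two-carbon unit, C2–C3, between C4 and C1: a titanocene-catalysed radical [4+2] annulation in which the tertiary C4 radical from the isopropenyl epoxide adds to a vinylboronate (C3–C4) and the resulting C2 radical cyclises onto a C1 sulfonylhydrazone (C1–C2). The step exploits the 1,4-relationship of the quaternary C4 (bearing C19–O) and the C1 methylene across the C5–C10 ring fusion; both epoxide epimers converge, C19–OH and an equatorial C2–boron (the later 2α-OH) result, and the hydrazone nitrogen is then expelled to leave C1 as CH2.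

Key step: step 6

Remark: labdane numbering (C1–C20, 5α-H, 10β-CH3) is used for all compounds, also the monocyclic ones; the epoxides 4–6 are carried as the mixture of both C4 epimers, which is harmless because C4 becomes planar in step 6.

Step 1
Reactants: 1 (R)-(−)-carvone
Product: 2 6-methylcarvone (C6 epimers)
Conditions: LDA, THF, −78 °C; MeI, −78 → 0 °C
Reagents that add atoms: methyl iodide, CI
Why: Kinetic α′-deprotonation and enolate C-methylation install the future C20 methyl on the future C10; the epimer mixture is acceptable because this centre is re-enolised in step 2.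

Step 2
Reactants: 2 6-methylcarvone
Product: 3 (5S,6R)-6-(hydroxymethyl)-2,6-dimethyl-5-(prop-1-en-2-yl)cyclohex-2-en-1-one
Conditions: LDA, THF, −78 °C; CH2O (gas, from cracked paraformaldehyde), −78 °C; aq NH4Cl, cold
Reagents that add atoms: formaldehyde, C=O
Why: Aldol addition of the fully substituted α′-enolate to formaldehyde should occur anti to the neighbouring isopropenyl group, setting quaternary C10 with CH2OH (future C1) trans and the methyl cis to that group.

Step 3
Reactants: 3 hydroxymethyl enone
Product: 4 (5R,6R)-6-(hydroxymethyl)-2,6-dimethyl-5-(2-methyloxiran-2-yl)cyclohex-2-en-1-one (both epoxide epimers)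
Conditions: mCPBA, NaHCO3, CH2Cl2, 0 °C
Reagents that add atoms: mCPBA, OOC(=O)c1cccc(Cl)c1
Why: Prilezhaev epoxidation is chemoselective for the electron-rich 1,1-disubstituted alkene over the electron-poor enone alkene; the new centre (future C4) forms as both epimers without consequence.

Step 4
Reactants: 4 epoxy alcohol
Product: 5 (1R,6R)-1,3-dimethyl-6-(2-methyloxiran-2-yl)-2-oxocyclohex-3-ene-1-carbaldehyde (both epoxide epimers)
Conditions: Dess–Martin periodinane, NaHCO3, CH2Cl2, 0 °C → rt
Reagents that add atoms: none
Why: Dess–Martin oxidation converts the neopentyl primary alcohol into the non-enolisable β-keto aldehyde under buffered conditions that spare epoxide and enone.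

Step 5
Reactants: 5 epoxy keto aldehyde
Product: 6 (E)-N′-tosylhydrazone of 5
Conditions: TsNHNH2, THF, 4 Å MS, rt
Reagents that add atoms: 4-methylbenzenesulfonohydrazide, Cc1ccc(cc1)S(=O)(=O)NN
Why: Hydrazone condensation should be far faster at the aldehyde than at the hindered conjugated ketone and gives the E sulfonylhydrazone that serves as a traceless radical acceptor at C1.

Step 6
Reactants: 6 epoxy hydrazone; 7 vinylboronic acid pinacol ester
Product: 8 19-hydroxy-2α-(pinacolboryl)-1-(2-tosylhydrazinyl)-11,12,13,14,15,16-hexanorlabd-7-en-9-one (C1 epimers)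
Conditions: Cp2TiCl2 (20 mol %), Mn dust, 2,4,6-collidine·HCl, 7 (10 equiv), THF, rt
Reagents that add atoms: none
Why: Proposed new method: Cp2TiCl formed in situ (trivalent titanium) opens either epoxide epimer of 6 by single-electron transfer to the same planar tertiary β-titanoxy radical at C4, which adds to the CH2 terminus of 7 (C3–C4 bond); the α-boryl radical at C2 then closes ring A by 6-exo-trig attack on the hydrazone carbon C1 (C1–C2 bond), and the hydrazinyl radical is reduced by a second Cp2TiCl and protonated by collidinium, which turns the catalyst over. The closest known reaction types are the titanocene-mediated reductive epoxide opening with intermolecular Giese addition to activated alkenes (Nugent–RajanBabu reagent), radical addition to vinylboronates, and stannane- or iron-hydride-mediated radical cyclisation onto sulfonylhydrazones; their merger in one flask is the untested part. C4 is set by 1,2-induction from C5: the radical should be attacked anti to the quaternary C10 while the bulky CH2O–[Ti] arm eclipses C5–H, which puts CH2O on the β (later axial) side and the methyl α. C2 is set in the chair-like transition state, where the boronate must sit equatorial (α) to avoid the syn-axial C10 methyl and C4 CH2O groups; C1 forms as an inconsequential mixture because its nitrogen is removed in step 7. The step needs the intermolecular addition to outrun four-membered ring closure of the C4 radical onto the enone and its reduction by titanium, which the large excess of 7 and the low standing concentration of Cp2TiCl should secure. It also needs the C2 radical to choose C1=N over the C9 carbonyl, which the much higher radical affinity of the hydrazone carbon should secure.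

Step 7
Reactants: 8 hydrazide boronate
Product: 9 19-hydroxy-2α-(pinacolboryl)-11,12,13,14,15,16-hexanorlabd-7-en-9-one
Conditions: NaOAc·3H2O, tert-dodecanethiol, EtOH, 75 °C
Reagents that add atoms: none
Why: Acetate-induced loss of sulfinate from the N-alkyl-N′-sulfonylhydrazide gives a monoalkyl diazene that expels N2 by a radical chain (the fragmentation stage of a Caglioti-type tosylhydrazone deoxygenation), leaving C1 as CH2, while the thiol should trap the C1 radical by H-atom transfer before a 1,2-boryl or 1,2-acyl (Dowd–Beckwith-type) shift.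

Step 8
Reactants: 9 boronate alcohol
Product: 10 19-acetoxy-2α-(pinacolboryl)-11,12,13,14,15,16-hexanorlabd-7-en-9-one
Conditions: Ac2O, pyridine, DMAP (cat.), CH2Cl2, rt
Reagents that add atoms: acetic anhydride, CC(=O)OC(C)=O
Why: With C2 still masked as its boronate the C19 hydroxyl is the only one present, so DMAP-catalysed acylation gives the C19 acetate without a selectivity problem.

Step 9
Reactants: 10 boronate acetate
Product: 11 19-acetoxy-2α-hydroxy-11,12,13,14,15,16-hexanorlabd-7-en-9-one
Conditions: NaBO3·4H2O, THF/H2O, rt
Reagents that add atoms: sodium perborate, [Na+].[O-]B1OO1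
Why: Perborate oxidation of the secondary alkyl boronate proceeds by 1,2-migration of C2 from boron to oxygen with retention, so the equatorial C2–B becomes the 2α alcohol while the mildly basic medium should spare the acetate.

Step 10
Reactants: 11 hydroxy acetate enone
Product: 12 19-acetoxy-2α-hydroxy-12,13,14,15,16-pentanorlabda-7,9(11)-diene
Conditions: Zn, CH2Br2, TiCl4, THF/CH2Cl2, 0 °C → rt
Reagents that add atoms: dibromomethane, BrCBr
Why: Takai–Lombardo methylenation with the non-basic titanium–zinc methylene reagent should convert the hindered, non-enolisable C9 ketone into the exocyclic C9=C11 alkene while tolerating acetate and free hydroxyl.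

Step 11
Reactants: 13 (tert-butyldimethylsilyloxy)acetaldehyde; 14 isopropenylmagnesium bromide
Product: 16 racemic 1-(tert-butyldimethylsilyloxy)-3-methylbut-3-en-2-yl diethyl phosphate, via magnesium alkoxide 15 (not isolated)
Conditions: 14, THF, −78 → 0 °C; then ClP(O)(OEt)2, 0 °C → rt
Reagents that add atoms: diethyl chlorophosphate, CCOP(=O)(Cl)OCC
Why: Grignard 1,2-addition to the aldehyde and trapping of the alkoxide with the chlorophosphate give the secondary allylic phosphate in one flask; its stereocentre is irrelevant because it becomes sp2 in step 12.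

Step 12
Reactants: 12 diene; 16 allylic phosphate
Product: 18 19-acetoxy-15-(tert-butyldimethylsilyloxy)labda-7,13E-dien-2α-ol, via B-alkyl-9-BBN adduct 17 (not isolated)
Conditions: 9-BBN dimer, THF, 0 °C → rt; then t-BuOK, CuOAc (10 mol %), 16, THF, 60 °C; aqueous work-up
Reagents that add atoms: none
Why: 9-BBN should add to the terminal C11 of the exocyclic alkene from the α face opposite the C10 methyl (setting 9α-H), and the derived alkylborate then undergoes copper-catalysed γ-selective anti-SN2′ allyl–alkyl coupling at the unsubstituted CH2 terminus of 16; the E alkene is expected because the transition state keeps the carbinol hydrogen, not CH2OTBS, eclipsed with the alkene (A1,3 strain).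

Step 13
Reactants: 18 silyl ether
Product: 19 19-acetoxylabda-7,13E-diene-2α,15-diol (target)
Conditions: HF·pyridine, pyridine/THF, 0 °C → rt
Reagents that add atoms: none
Why: Fluoride-mediated cleavage of the primary allylic silyl ether under buffered conditions should leave the acetate, the secondary alcohol and both alkenes untouched.

Compound list
1 | (R)-(−)-carvone | CC(=C)[C@@H]1CC=C(C)C(=O)C1 | starting material
2 | 6-methylcarvone, (5R)-2,6-dimethyl-5-(prop-1-en-2-yl)cyclohex-2-en-1-one, C6 epimers | CC(=C)[C@@H]1CC=C(C)C(=O)C1C | intermediate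
3 | (5S,6R)-6-(hydroxymethyl)-2,6-dimethyl-5-(prop-1-en-2-yl)cyclohex-2-en-1-one (CH2OH trans to isopropenyl) | CC(=C)[C@@H]1CC=C(C)C(=O)[C@@]1(C)CO | intermediate
4 | (5R,6R)-6-(hydroxymethyl)-2,6-dimethyl-5-(2-methyloxiran-2-yl)cyclohex-2-en-1-one, both epoxide epimers | CC1(CO1)[C@@H]2CC=C(C)C(=O)[C@@]2(C)CO | intermediate
5 | (1R,6R)-1,3-dimethyl-6-(2-methyloxiran-2-yl)-2-oxocyclohex-3-ene-1-carbaldehyde, both epoxide epimers | CC1(CO1)[C@@H]2CC=C(C)C(=O)[C@@]2(C)C=O | intermediate
6 | N′-[(E)-{(1R,6R)-1,3-dimethyl-6-(2-methyloxiran-2-yl)-2-oxocyclohex-3-en-1-yl}methylidene]-4-methylbenzenesulfonohydrazide, both epoxide epimers | CC1(CO1)[C@@H]2CC=C(C)C(=O)[C@@]2(C)/C=N/NS(=O)(=O)c3ccc(C)cc3 | intermediate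
7 | vinylboronic acid pinacol ester | C=CB1OC(C)(C)C(C)(C)O1 | starting material
8 | 19-hydroxy-2α-(pinacolboryl)-1-(2-tosylhydrazinyl)-11,12,13,14,15,16-hexanorlabd-7-en-9-one (4α-CH3, 5α-H, 10β-CH3; C1 epimers) | OC[C@@]1(C)C[C@H](B2OC(C)(C)C(C)(C)O2)C(NNS(=O)(=O)c3ccc(C)cc3)[C@]4(C)C(=O)C(C)=CC[C@@H]14 | intermediate
9 | 19-hydroxy-2α-(pinacolboryl)-11,12,13,14,15,16-hexanorlabd-7-en-9-one | OC[C@@]1(C)C[C@H](B2OC(C)(C)C(C)(C)O2)C[C@]3(C)C(=O)C(C)=CC[C@@H]13 | intermediate
10 | 19-acetoxy-2α-(pinacolboryl)-11,12,13,14,15,16-hexanorlabd-7-en-9-one | CC(=O)OC[C@@]1(C)C[C@H](B2OC(C)(C)C(C)(C)O2)C[C@]3(C)C(=O)C(C)=CC[C@@H]13 | intermediate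
11 | 19-acetoxy-2α-hydroxy-11,12,13,14,15,16-hexanorlabd-7-en-9-one | CC(=O)OC[C@@]1(C)C[C@H](O)C[C@]2(C)C(=O)C(C)=CC[C@@H]12 | intermediate
12 | 19-acetoxy-2α-hydroxy-12,13,14,15,16-pentanorlabda-7,9(11)-diene | CC(=O)OC[C@@]1(C)C[C@H](O)C[C@]2(C)C(=C)C(C)=CC[C@@H]12 | intermediate
13 | (tert-butyldimethylsilyloxy)acetaldehyde | CC(C)(C)[Si](C)(C)OCC=O | starting material
14 | isopropenylmagnesium bromide | CC(=C)[Mg]Br | starting material
15 | bromomagnesium 1-(tert-butyldimethylsilyloxy)-3-methylbut-3-en-2-olate (racemic) | CC(=C)C(CO[Si](C)(C)C(C)(C)C)O[Mg]Br | intermediate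
16 | 1-(tert-butyldimethylsilyloxy)-3-methylbut-3-en-2-yl diethyl phosphate (racemic) | C=C(C)C(CO[Si](C)(C)C(C)(C)C)OP(=O)(OCC)OCC | intermediate
17 | C11 B-alkyl-9-BBN adduct of 12 (9α-H), C2 hydroxyl as its 9-BBN borinate | CC(=O)OC[C@@]1(C)C[C@H](OB3C4CCCC3CCC4)C[C@]2(C)[C@@H](CB5C6CCCC5CCC6)C(C)=CC[C@@H]12 | intermediate
18 | 19-acetoxy-15-(tert-butyldimethylsilyloxy)labda-7,13E-dien-2α-ol | CC(=O)OC[C@@]1(C)C[C@H](O)C[C@]2(C)[C@@H](CC/C(C)=C/CO[Si](C)(C)C(C)(C)C)C(C)=CC[C@@H]12 | intermediate
19 | 19-acetoxylabda-7,13E-diene-2α,15-diol | CC(=O)OC[C@@]1(C)C[C@H](O)C[C@]2(C)[C@@H](CC/C(C)=C/CO)C(C)=CC[C@@H]12 | target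

Total step count: 13. Longest linear sequence: 12 steps (steps 1–10, 12 and 13 from 1); step 11 is a one-step side branch.

Steps most likely to fail

Step 6 (Proposed new method). The C2 radical may be reduced by titanium before it cyclises, the C4 radical may close a four-membered ring onto the enone instead of adding to 7, or the intermolecular addition may show poor facial selectivity at C4. The fallback uses known stannane radical-chain chemistry and sets out from 5. Acetyl bromide (CH2Cl2, 0 °C) should open the epoxide at its tertiary carbon to give the tertiary bromide with primary acetate F1. Condensation with tosylhydrazide gives hydrazone F2. Bu3SnH (slow addition) and AIBN with excess 7 in benzene at 80 °C then effect Giese addition of the tertiary radical to the vinylboronate and 6-exo cyclisation onto the sulfonylhydrazone, giving hydrazide acetate F3 (any C4 epimer being separated here). The conditions of step 7 convert F3 into 10, where the route is rejoined.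

Step 7. After loss of N2 the C1 radical may undergo a 1,2-boryl shift from C2 faster than H-atom transfer, scrambling the boronate position. The fallback sets out from 8 and removes boron first: NaBO3·4H2O oxidises 8 to diol hydrazide F4; NaOAc·3H2O with the thiol in hot EtOH then gives diol enone F5; selective acetylation of the primary C19 hydroxyl (AcCl, 2,4,6-collidine, CH2Cl2, −78 °C) returns to 11.

Step 12. Transfer of the β-branched alkyl group from boron to copper may be sluggish, attack may occur at the wrong allyl terminus, or the new alkene may form with poor E selectivity. The fallback sets out from 12 and switches to a cross-electrophile coupling. Hydroboration as before and iodinolysis of the borane (ICl, NaOAc, MeOH, 0 °C) give primary iodide F6. Nickel-catalysed reductive coupling of F6 with 16 (NiBr2·glyme, 4,4′-di-tert-butyl-2,2′-bipyridine, Zn, DMA) then proceeds through a C11 radical and a π-allylnickel intermediate that can equilibrate to the syn form and couples at its less hindered CH2 terminus, returning to 18.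

Further compounds
F1 | step 6 | 2-bromo-2-[(1R,2R)-2-formyl-2,4-dimethyl-3-oxocyclohex-4-en-1-yl]propyl acetate (C4 epimers) | CC(=O)OCC(C)(Br)[C@@H]1CC=C(C)C(=O)[C@@]1(C)C=O
F2 | step 6 | (E)-N′-tosylhydrazone of F1 | CC(=O)OCC(C)(Br)[C@@H]1CC=C(C)C(=O)[C@@]1(C)/C=N/NS(=O)(=O)c2ccc(C)cc2
F3 | step 6 | 19-acetoxy-2α-(pinacolboryl)-1-(2-tosylhydrazinyl)-11,12,13,14,15,16-hexanorlabd-7-en-9-one (C1 epimers) | CC(=O)OC[C@@]1(C)C[C@H](B2OC(C)(C)C(C)(C)O2)C(NNS(=O)(=O)c3ccc(C)cc3)[C@]4(C)C(=O)C(C)=CC[C@@H]14
F4 | step 7 | 2α,19-dihydroxy-1-(2-tosylhydrazinyl)-11,12,13,14,15,16-hexanorlabd-7-en-9-one (C1 epimers) | OC[C@@]1(C)C[C@H](O)C(NNS(=O)(=O)c2ccc(C)cc2)[C@]3(C)C(=O)C(C)=CC[C@@H]13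
F5 | step 7 | 2α,19-dihydroxy-11,12,13,14,15,16-hexanorlabd-7-en-9-one | OC[C@@]1(C)C[C@H](O)C[C@]2(C)C(=O)C(C)=CC[C@@H]12
F6 | step 12 | 19-acetoxy-11-iodo-12,13,14,15,16-pentanorlabd-7-en-2α-ol | CC(=O)OC[C@@]1(C)C[C@H](O)C[C@]2(C)[C@@H](CI)C(C)=CC[C@@H]12
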